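C2 and C3 refer to flavanone numbering unless "of the chain" is added.

Cuts, in retrosynthetic order: O1–C2 of ring C; C2–C3 (aldol); the C3–O bond (hydroxylation of an acetyl CH3); O5–CH3; C6–C1'' (geranyl to ring A).
Enabling feature: C2 is benzylic to ring B and para to the 4'-OH, so its hydroxyl can leave to give a planar para-quinone methide. The C8a phenol of ring A reaches that carbon through a six-membered ring. O5 is a methyl ether and O7 is out of reach, so only O1 can close.
Forward order: rings A and B are bought. Geranyl goes onto ring A, the three phenols are told apart (two TIPS ethers, then methyl), the acetyl group is hydroxylated, ring B is joined by the aldol, all silyl groups fall together, and ring C closes last.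
Stereochemistry: C3 (R) comes from the catalyst-controlled face of a zinc enediolate. C2 (R) is relayed from C3 in the reversible closure (ring B and 3-OH equatorial), so both aldol epimers converge. The E-alkene is bought with geranyl bromide.
Protecting groups: one kind only (TIPS on O7, O8a and O4'), so the closure itself delivers the target. The chain meets neither an alkene-attacking oxidant nor an acid stronger than a pyridinium salt.

Key step: step 8

Abbreviations: geranyl = (2E)-3,7-dimethylocta-2,6-dien-1-yl; TIPS = triisopropylsilyl.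
The ligand enantiomer that leads to the 2R ketol is assigned by a first run; the two are equally available, and nothing else changes with the choice.

Step 1
Reactants: 1 2,4,6-trihydroxyacetophenone; 2 geranyl bromide
Product: 3 1-(3-geranyl-2,4,6-trihydroxyphenyl)ethanone
Conditions: K2CO3 (1 equiv), acetone, reflux; 1 in slight excess
Reagents that add atoms: none
Why: C-alkylation of a phloroglucinol-type phenoxide by a soft allylic bromide (SN2 at the primary carbon, which keeps the E-alkene) is the standard entry to 3-geranylphloroacetophenone, and since the two open ring positions of 1 are equivalent only one mono-C-geranyl isomer can form.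

Step 2
Reactants: 3 1-(3-geranyl-2,4,6-trihydroxyphenyl)ethanone
Product: 4 1-[3-geranyl-2-hydroxy-4,6-bis(triisopropylsilyloxy)phenyl]ethanone
Conditions: TIPSCl (2.2 equiv), imidazole, DMF, 0 °C → rt
Reagents that add atoms: triisopropylsilyl chloride, CC(C)[Si](Cl)(C(C)C)C(C)C
Why: Selective silyl ether formation: the unchelated 4-OH and the less crowded ortho 6-OH are silylated, whereas the 2-OH, wedged between acetyl and geranyl and locked in the hydrogen bond to the carbonyl, should stay free against a reagent as bulky as TIPSCl.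

Step 3
Reactants: 4 1-[3-geranyl-2-hydroxy-4,6-bis(triisopropylsilyloxy)phenyl]ethanone
Product: 5 1-[3-geranyl-2-methoxy-4,6-bis(triisopropylsilyloxy)phenyl]ethanone
Conditions: MeOH, PPh3, DIAD, THF, 0 °C → rt
Reagents that add atoms: methanol, CO
Why: Mitsunobu etherification: the remaining phenol is acidic enough to protonate the betaine and then attacks the unhindered methyl carbon of the methoxyphosphonium ion, and the base-free medium leaves the acyl-activated aryl silyl ethers in place.

Step 4
Reactants: 5 1-[3-geranyl-2-methoxy-4,6-bis(triisopropylsilyloxy)phenyl]ethanone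
Product: 7 1-[3-geranyl-2-methoxy-4,6-bis(triisopropylsilyloxy)phenyl]-2-hydroxyethanone, via potassium enolate 6 (not isolated)
Conditions: KN(SiMe3)2 (1.1 equiv), THF, −78 °C; 2-(phenylsulfonyl)-3-phenyloxaziridine (1.3 equiv), −78 °C; AcOH quench
Reagents that add atoms: 2-(phenylsulfonyl)-3-phenyloxaziridine, O=S(=O)(c1ccccc1)N1OC1c1ccccc1
Why: Davis oxidation of a kinetic ketone enolate: the acetyl CH3 holds the only acidic C–H, the N-sulfonyloxaziridine hands its oxygen to the enolate carbon at −78 °C without touching trisubstituted alkenes, and the bulk of TIPS holds back silyl transfer from the ortho oxygen to the enolate or alkoxide oxygen.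

Step 5
Reactants: 8 4-hydroxybenzaldehyde
Product: 9 4-(triisopropylsilyloxy)benzaldehyde
Conditions: TIPSCl, imidazole, CH2Cl2, rt
Reagents that add atoms: triisopropylsilyl chloride, CC(C)[Si](Cl)(C(C)C)C(C)C
Why: Routine silyl ether formation on an unhindered phenol, which leaves the aldehyde untouched and gives ring B the same fluoride-labile group as ring A.

Step 6
Reactants: 7 1-[3-geranyl-2-methoxy-4,6-bis(triisopropylsilyloxy)phenyl]-2-hydroxyethanone; 9 4-(triisopropylsilyloxy)benzaldehyde
Product: 10 (2R)-1-[3-geranyl-2-methoxy-4,6-bis(triisopropylsilyloxy)phenyl]-2,3-dihydroxy-3-[4-(triisopropylsilyloxy)phenyl]propan-1-one, both epimers at C3 of the chain (syn-(2R,3S) expected to prevail over anti-(2R,3R)), not separated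
Conditions: ProPhenol [2,6-bis[2-(hydroxydiphenylmethyl)pyrrolidin-1-ylmethyl]-4-methylphenol] (10 mol %, enantiomer chosen for the 2R ketol), Et2Zn (20 mol %), 4 Å MS, THF, −35 → −20 °C; 9 (2 equiv)
Reagents that add atoms: none
Why: Direct catalytic asymmetric aldol addition of an α-hydroxy aryl ketone under dinuclear zinc–ProPhenol catalysis: 7 binds as a chelated enediolate with one face covered by the diphenylcarbinol arms of the ligand, which fixes the ketol carbon as R whichever face of the aldehyde is attacked, so the benzylic epimers are carried on together, and the non-enolisable aldehyde can be used in excess to push the hindered donor to conversion.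

Step 7
Reactants: 10 (2R)-tris-TIPS aldol adduct, both benzylic epimers
Product: 11 (2R)-1-(3-geranyl-4,6-dihydroxy-2-methoxyphenyl)-2,3-dihydroxy-3-(4-hydroxyphenyl)propan-1-one, both epimers at C3 of the chain
Conditions: Bu4NF (3.3 equiv), AcOH (3.5 equiv), THF, 0 °C → rt
Reagents that add atoms: none
Why: Fluoride cleavage of aryl silyl ethers, driven by the Si–F bond and the good phenoxide leaving groups, frees all three phenols at once, while the acetic acid buffer keeps alkoxide and phenoxide levels too low for retro-aldol cleavage or enolisation at the ketol carbon.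

Step 8
Reactants: 11 (2R)-1-(3-geranyl-4,6-dihydroxy-2-methoxyphenyl)-2,3-dihydroxy-3-(4-hydroxyphenyl)propan-1-one, both benzylic epimers
Product: 13 (2R,3R)-6-geranyl-3,7-dihydroxy-2-(4-hydroxyphenyl)-5-methoxychroman-4-one, via para-quinone methide 12 (not isolated)
Conditions: pyridinium p-toluenesulfonate (10 mol %), (CF3)2CHOH–CH2Cl2 1:4, 0.005 M, 23 °C
Reagents that add atoms: none
Why: Hydrogen bonding from the fluorinated alcohol and the pyridinium proton turn the benzylic hydroxyl into a leaving group, the para 4'-OH pushes it out, and both benzylic epimers of 11 collapse to the same planar quinone methide 12, in which only the neighbouring carbinol centre survives. The phenol ortho to the ketone then adds to the exocyclic methide carbon, a 1,6-conjugate addition that restores the aromaticity of ring B and is a 6-exo-trig closure forming O1–C2 and ring C. The closest known reactions are the acid-induced cyclisation of 1-aryl-3-(2-hydroxyaryl)propane-1,2-diols to 2,3-trans-flavan-3-ols and the C2 epimerisation of 4'-hydroxylated dihydroflavonols, which opens and recloses this very bond through the same kind of intermediate. C2 is controlled by C3: in the half-chair transition state ring B and the 3-OH both sit equatorial, which gives 2R from 3R, and because the free 4'-OH keeps the closure reversible any 2,3-cis product should reopen and drain into the more stable trans isomer. The step needs closure to beat loss of the C3 proton (achiral α-hydroxychalcone), 1,2-shift of the aroyl group and intermolecular trapping; the absence of base, the neutral rather than cationic nature of 12, the closeness of the one phenol that can reach C2 and high dilution should secure this. Trisubstituted alkenes are not protonated at this acidity, so the geranyl chain and the adjacent 7-OH should not cyclise.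

Compound list
1 | 2,4,6-trihydroxyacetophenone | CC(=O)c1c(O)cc(O)cc1O | starting material
2 | geranyl bromide | CC(C)=CCC/C(C)=C/CBr | starting material
3 | 1-(3-geranyl-2,4,6-trihydroxyphenyl)ethanone | CC(=O)c1c(O)cc(O)c(C/C=C(\C)CCC=C(C)C)c1O | intermediate
4 | 1-[3-geranyl-2-hydroxy-4,6-bis(triisopropylsilyloxy)phenyl]ethanone | Oc1c(C/C=C(\C)CCC=C(C)C)c(O[Si](C(C)C)(C(C)C)C(C)C)cc(O[Si](C(C)C)(C(C)C)C(C)C)c1C(C)=O | intermediate
5 | 1-[3-geranyl-2-methoxy-4,6-bis(triisopropylsilyloxy)phenyl]ethanone | COc1c(C/C=C(\C)CCC=C(C)C)c(O[Si](C(C)C)(C(C)C)C(C)C)cc(O[Si](C(C)C)(C(C)C)C(C)C)c1C(C)=O | intermediate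
6 | potassium enolate of 5 (not isolated) | COc1c(C/C=C(\C)CCC=C(C)C)c(O[Si](C(C)C)(C(C)C)C(C)C)cc(O[Si](C(C)C)(C(C)C)C(C)C)c1C(=C)[O-].[K+] | intermediate
7 | 1-[3-geranyl-2-methoxy-4,6-bis(triisopropylsilyloxy)phenyl]-2-hydroxyethanone | COc1c(C/C=C(\C)CCC=C(C)C)c(O[Si](C(C)C)(C(C)C)C(C)C)cc(O[Si](C(C)C)(C(C)C)C(C)C)c1C(=O)CO | intermediate
8 | 4-hydroxybenzaldehyde | O=Cc1ccc(O)cc1 | starting material
9 | 4-(triisopropylsilyloxy)benzaldehyde | O=Cc1ccc(O[Si](C(C)C)(C(C)C)C(C)C)cc1 | intermediate
10 | (2R)-1-[3-geranyl-2-methoxy-4,6-bis(triisopropylsilyloxy)phenyl]-2,3-dihydroxy-3-[4-(triisopropylsilyloxy)phenyl]propan-1-one, both C3 epimers | COc1c(C/C=C(\C)CCC=C(C)C)c(O[Si](C(C)C)(C(C)C)C(C)C)cc(O[Si](C(C)C)(C(C)C)C(C)C)c1C(=O)[C@H](O)C(O)c1ccc(O[Si](C(C)C)(C(C)C)C(C)C)cc1 | intermediate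
11 | (2R)-1-(3-geranyl-4,6-dihydroxy-2-methoxyphenyl)-2,3-dihydroxy-3-(4-hydroxyphenyl)propan-1-one, both C3 epimers | COc1c(C/C=C(\C)CCC=C(C)C)c(O)cc(O)c1C(=O)[C@H](O)C(O)c1ccc(O)cc1 | intermediate
12 | (2R)-1-(3-geranyl-4,6-dihydroxy-2-methoxyphenyl)-2-hydroxy-3-(4-oxocyclohexa-2,5-dien-1-ylidene)propan-1-one (not isolated) | COc1c(C/C=C(\C)CCC=C(C)C)c(O)cc(O)c1C(=O)[C@H](O)C=C1C=CC(=O)C=C1 | intermediate
13 | (2R,3R)-6-geranyl-3,7-dihydroxy-2-(4-hydroxyphenyl)-5-methoxychroman-4-one (CNP0177937.1) | COc1c(C/C=C(\C)CCC=C(C)C)c(O)cc2c1C(=O)[C@H](O)[C@@H](c1ccc(O)cc1)O2 | target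

Total step count: 8. Longest linear sequence: 7 steps (1 → 3 → 4 → 5 → 7 → 10 → 11 → 13); step 5 is the only side branch.

Steps most likely to fail

Step 6. The di-ortho-substituted aryl group is twisted out of the carbonyl plane and crowds the zinc pocket, and addition to an electron-rich aldehyde is reversible. Slow turnover and erosion of the facial selectivity at the ketol carbon are the dangers.
- The fallback sets out from enolate 6 and returns at quinone methide 12. It sets the same carbinol carbon by a nucleophilic epoxidation that only an enone can undergo.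
- Enolate 6 is added to 9 at −78 °C and quenched with AcOH to give the racemic β-hydroxy ketone F1.
- MsCl and Et3N in CH2Cl2 take F1 through the benzylic mesylate F2 to the (E)-chalcone F3.
- Juliá–Colonna epoxidation (poly-L-leucine, urea–H2O2, DBU, THF) should give the trans-(2R,3S)-epoxy ketone F4, whose Cα–O bond is the future C3–OH.
- Buffered fluoride as in step 7 frees the triphenol epoxide F5. Under the conditions of step 8 the 4'-OH opens the benzylic C–O bond of F5 to give 12, which closes to 13.

Step 8. The acyl and hydroxyl groups on the neighbouring carbon slow the ionisation. If more forcing acid becomes necessary, proton loss from C3, aroyl migration and protonation of the chain gain ground.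
- The fallback sets out from 10 and returns at 12. It replaces acid ionisation of a hydroxyl by fluoride-triggered 1,6-elimination of a true leaving group, the reaction on which 4-silyloxybenzyl self-immolative linkers rest.
- 1,1'-Carbonyldiimidazole in CH2Cl2 ties the diol of 10 into the (4R)-cyclic carbonate F6 (both C5 epimers).
- Bu4NF and AcOH in THF at −20 → 0 °C give the desilylated carbonate F7.
- The free 4'-OH of F7 expels the benzylic carbonate oxygen. Loss of CO2 leaves the C3 hydroxyl and 12, which closes to 13 without any added acid.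

Step 4. A methyl ketone enolate can add to the sulfonimine left by the oxidant, condense with unreacted ketone or be oxidised a second time.
- The fallback sets out from enolate 6 and returns at 7. It brings in the oxygen as a nucleophile.
- Enolate 6 is trapped with Me3SiCl to give the trimethylsilyl enol ether F8.
- NBS in THF at −78 °C brominates the enol ether carbon, which is far more nucleophilic than the chain alkenes, to give the bromo ketone F9.
- CsO2CH in MeCN displaces bromide to give the formate ester F10.
- KHCO3 in MeOH at 0 °C removes the formyl group to give 7.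

Further compounds
F1 | step 6 | rac-1-[3-geranyl-2-methoxy-4,6-bis(triisopropylsilyloxy)phenyl]-3-hydroxy-3-[4-(triisopropylsilyloxy)phenyl]propan-1-one | COc1c(C/C=C(\C)CCC=C(C)C)c(O[Si](C(C)C)(C(C)C)C(C)C)cc(O[Si](C(C)C)(C(C)C)C(C)C)c1C(=O)CC(O)c1ccc(O[Si](C(C)C)(C(C)C)C(C)C)cc1
F2 | step 6 | methanesulfonate of F1 (not isolated) | COc1c(C/C=C(\C)CCC=C(C)C)c(O[Si](C(C)C)(C(C)C)C(C)C)cc(O[Si](C(C)C)(C(C)C)C(C)C)c1C(=O)CC(OS(C)(=O)=O)c1ccc(O[Si](C(C)C)(C(C)C)C(C)C)cc1
F3 | step 6 | (E)-1-[3-geranyl-2-methoxy-4,6-bis(triisopropylsilyloxy)phenyl]-3-[4-(triisopropylsilyloxy)phenyl]prop-2-en-1-one | COc1c(C/C=C(\C)CCC=C(C)C)c(O[Si](C(C)C)(C(C)C)C(C)C)cc(O[Si](C(C)C)(C(C)C)C(C)C)c1C(=O)/C=C/c1ccc(O[Si](C(C)C)(C(C)C)C(C)C)cc1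
F4 | step 6 | [3-geranyl-2-methoxy-4,6-bis(triisopropylsilyloxy)phenyl][(2R,3S)-3-[4-(triisopropylsilyloxy)phenyl]oxiran-2-yl]methanone | COc1c(C/C=C(\C)CCC=C(C)C)c(O[Si](C(C)C)(C(C)C)C(C)C)cc(O[Si](C(C)C)(C(C)C)C(C)C)c1C(=O)[C@@H]1O[C@H]1c1ccc(O[Si](C(C)C)(C(C)C)C(C)C)cc1
F5 | step 6 | (3-geranyl-4,6-dihydroxy-2-methoxyphenyl)[(2R,3S)-3-(4-hydroxyphenyl)oxiran-2-yl]methanone | COc1c(C/C=C(\C)CCC=C(C)C)c(O)cc(O)c1C(=O)[C@@H]1O[C@H]1c1ccc(O)cc1
F6 | step 8 | (4R)-4-[3-geranyl-2-methoxy-4,6-bis(triisopropylsilyloxy)benzoyl]-5-[4-(triisopropylsilyloxy)phenyl]-1,3-dioxolan-2-one, both C5 epimers | COc1c(C/C=C(\C)CCC=C(C)C)c(O[Si](C(C)C)(C(C)C)C(C)C)cc(O[Si](C(C)C)(C(C)C)C(C)C)c1C(=O)[C@@H]1OC(=O)OC1c1ccc(O[Si](C(C)C)(C(C)C)C(C)C)cc1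
F7 | step 8 | (4R)-4-(3-geranyl-4,6-dihydroxy-2-methoxybenzoyl)-5-(4-hydroxyphenyl)-1,3-dioxolan-2-one, both C5 epimers (not isolated) | COc1c(C/C=C(\C)CCC=C(C)C)c(O)cc(O)c1C(=O)[C@@H]1OC(=O)OC1c1ccc(O)cc1
F8 | step 4 | trimethylsilyl enol ether of 5 | COc1c(C/C=C(\C)CCC=C(C)C)c(O[Si](C(C)C)(C(C)C)C(C)C)cc(O[Si](C(C)C)(C(C)C)C(C)C)c1C(=C)O[Si](C)(C)C
F9 | step 4 | 2-bromo-1-[3-geranyl-2-methoxy-4,6-bis(triisopropylsilyloxy)phenyl]ethanone | COc1c(C/C=C(\C)CCC=C(C)C)c(O[Si](C(C)C)(C(C)C)C(C)C)cc(O[Si](C(C)C)(C(C)C)C(C)C)c1C(=O)CBr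
F10 | step 4 | 2-[3-geranyl-2-methoxy-4,6-bis(triisopropylsilyloxy)phenyl]-2-oxoethyl formate | COc1c(C/C=C(\C)CCC=C(C)C)c(O[Si](C(C)C)(C(C)C)C(C)C)cc(O[Si](C(C)C)(C(C)C)C(C)C)c1C(=O)COC=O
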